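**Retrosynthetic overview**

- Feature: C8 of the coumarin benzene ring lies between the C7 methoxy oxygen and the lactone ring oxygen O1 (on C8a) and carries side-chain carbon C1'. The C2' oxygen together with the isopropenyl group (C3', its CH2 and CH3) is a masked 3,3-dimethyloxirane.
- Late disconnections: O1'–Si (protecting group), O2'–isovaleryl (acylation), then C2'–OH/C3'=CH2 back to the C2'–C3' oxirane (base-mediated isomerisation).
- Key disconnection C8–C1': the 8-magnesio-7-methoxycoumarin from the 8-iodide adds to (S)-3,3-dimethyloxirane-2-carbaldehyde under Felkin–Anh control, which sets C1'.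
- Precursors: the iodide from umbelliferone (C8 iodination, O-methylation); the aldehyde from prenol (Sharpless epoxidation, which sets C2', then oxidation).
- Rings: the coumarin bicycle is bought intact; the only ring made is the oxirane (step 3), and it is opened again in step 7.

Key step: step 5

Remark: C1', C2' and C3' are the side-chain carbons counted from coumarin C8. The enantiomeric purity of the target is fixed in the Sharpless step, so it should be assayed at the epoxy alcohol and, if needed, raised by recrystallising the coumarin epoxy alcohol from the key step, which is expected to crystallise.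

**Route**

Step 1
Reactants: 1 umbelliferone (7-hydroxy-2H-chromen-2-one)
Product: 2 7-hydroxy-8-iodo-2H-chromen-2-one
Conditions: I2 (1.0 equiv), KI, 20% aq. NH3, 0 °C → rt; then dil. HCl
Reagents that add atoms: iodine, II
Why: Electrophilic aromatic iodination of the 7-oxido coumarin should go to C8, the carbon ortho to the phenoxide and flanked by the ring oxygen (the position that also reacts first in aminomethylation and formylation of umbelliferone), and one equivalent of I2 at low temperature limits attack at C6.

Step 2
Reactants: 2 7-hydroxy-8-iodo-2H-chromen-2-one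
Product: 3 8-iodo-7-methoxy-2H-chromen-2-one
Conditions: MeI, K2CO3, acetone, reflux
Reagents that add atoms: iodomethane, CI
Why: Williamson O-methylation (SN2 of the potassium phenoxide on MeI) under conditions to which the lactone and the aryl iodide are inert.

Step 3
Reactants: 4 prenol (3-methylbut-2-en-1-ol)
Product: 5 [(2R)-3,3-dimethyloxiran-2-yl]methanol
Conditions: Ti(OiPr)4 (5 mol%), D-(−)-diisopropyl tartrate (6 mol%), cumene hydroperoxide (1.1 equiv), 4 Å MS, CH2Cl2, −20 °C; non-aqueous work-up, bulb-to-bulb distillation
Reagents that add atoms: cumene hydroperoxide, CC(C)(OO)c1ccccc1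
Why: Katsuki–Sharpless asymmetric epoxidation, in which the titanium tartrate complex binds both the allylic alcohol and the hydroperoxide and delivers oxygen to one enantioface of the alkene; with the D-(−)-tartrate the established correlation for this substrate class gives the (2R)-epoxy alcohol (the L-(+)-ester gives 2S), and this centre becomes C2'.

Step 4
Reactants: 5 [(2R)-3,3-dimethyloxiran-2-yl]methanol
Product: 6 (2S)-3,3-dimethyloxirane-2-carbaldehyde
Conditions: (COCl)2, DMSO, CH2Cl2, −78 °C; Et3N, −78 → 0 °C; cold brine wash, careful concentration, bulb-to-bulb distillation; kept as a THF solution over 4 Å MS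
Reagents that add atoms: none
Why: Swern oxidation (activated-DMSO oxidation through the alkoxysulfonium ylide) stops at the aldehyde under cold, non-acidic conditions that keep the oxirane closed, and the oxirane C–H is not enolised, so the centre keeps its geometry and only its descriptor changes from R to S through the priority change.

Step 5
Reactants: 3 8-iodo-7-methoxy-2H-chromen-2-one; 6 (2S)-3,3-dimethyloxirane-2-carbaldehyde
Product: 9 erythro epoxy alcohol 8-[(R)-[(2R)-3,3-dimethyloxiran-2-yl](hydroxy)methyl]-7-methoxy-2H-chromen-2-one, via arylmagnesium chloride 7 (not isolated), via chloromagnesium alkoxide 8 (not isolated)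
Conditions: 3, iPrMgCl·LiCl (1.05 equiv), THF, −40 °C, 30 min; then 6 (1.3 equiv), −78 → −40 °C; sat. aq. NH4Cl at −40 °C
Reagents that add atoms: none
Why: Iodine–magnesium exchange between 3 and iPrMgCl·LiCl (through an iodine ate species) should be fast at −40 °C, because the C8 carbanion is stabilised inductively by its two flanking oxygens and by coordination of magnesium to the methoxy group, so it outruns attack of the alkylmagnesium on the lactone; the resulting 7 then adds to the aldehyde carbon of 6 in a polar 1,2-addition that forms the C8–C1' bond. The closest known reaction type is the addition of functionalised arylmagnesium reagents, made by halogen–magnesium exchange, to 2,3-epoxy aldehydes. No ring is closed. The new stereocentre C1' is controlled by the existing C2' centre through the polar Felkin–Anh model: the oxirane C2'–O bond stands antiperiplanar to the incoming aryl group, which approaches past H-2', and this leads to the erythro (1'R,2'R) alcohol. The step needs facial selectivity at the carbonyl and chemoselectivity for the aldehyde over the lactone and the oxirane; the first is secured by the poor chelating power of the oxirane oxygen in THF and by the C3' methyl cis to the formyl group, which crowds the competing rotamers, the second by the low temperature and the much higher electrophilicity of the aldehyde. C2' is not at risk, because the oxirane C–H is not removed by the arylmagnesium.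

Step 6
Reactants: 9 erythro epoxy alcohol 8-[(R)-[(2R)-3,3-dimethyloxiran-2-yl](hydroxy)methyl]-7-methoxy-2H-chromen-2-one
Product: 10 8-[(R)-[(2R)-3,3-dimethyloxiran-2-yl](triethylsilyloxy)methyl]-7-methoxy-2H-chromen-2-one
Conditions: TESCl (1.5 equiv), imidazole (3 equiv), DMAP (cat.), DMF, 0 °C → rt
Reagents that add atoms: chlorotriethylsilane, CC[Si](Cl)(CC)CC
Why: Imidazole-promoted silylation of the secondary alcohol needs no Lewis acid, so the acid-sensitive trisubstituted oxirane stays closed, and the TES ether keeps O1' from binding the aluminium reagent or starting a Payne rearrangement and leaves O2' as the only oxygen to be freed next.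

Step 7
Reactants: 10 8-[(R)-[(2R)-3,3-dimethyloxiran-2-yl](triethylsilyloxy)methyl]-7-methoxy-2H-chromen-2-one
Product: 12 allylic alcohol 8-[(1R,2S)-2-hydroxy-3-methyl-1-(triethylsilyloxy)but-3-en-1-yl]-7-methoxy-2H-chromen-2-one, via diethylaluminium alkoxide 11 (not isolated)
Conditions: Et2Al(TMP) (4 equiv; made from 2,2,6,6-tetramethylpiperidine, n-BuLi and Et2AlCl in toluene, 0 °C), toluene, 0 °C → rt; aq. KNaC4H4O6 (potassium sodium tartrate)
Reagents that add atoms: none
Why: Aluminium amide-mediated isomerisation of an epoxide to an allylic alcohol: aluminium binds the oxirane oxygen and the hindered amide nitrogen (too bulky to attack the lactone) removes a proton from the C3' methyl group cis to H-2' in a cyclic syn-elimination, so the C3'–O bond breaks at the tertiary carbon, the isopropenyl group appears, and the C2'–O bond and with it the C2' configuration are untouched (descriptor now S through the priority change).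

Step 8
Reactants: 12 allylic alcohol 8-[(1R,2S)-2-hydroxy-3-methyl-1-(triethylsilyloxy)but-3-en-1-yl]-7-methoxy-2H-chromen-2-one; 13 isovaleric anhydride (3-methylbutanoic anhydride)
Product: 14 (1R,2S)-1-(7-methoxy-2-oxo-2H-chromen-8-yl)-3-methyl-1-(triethylsilyloxy)but-3-en-2-yl 3-methylbutanoate
Conditions: 13 (2 equiv), Et3N (3 equiv), DMAP (0.2 equiv), CH2Cl2, 0 °C → rt
Reagents that add atoms: isovaleric anhydride (compound 13), CC(C)CC(=O)OC(=O)CC(C)C
Why: DMAP-catalysed acylation through the N-acylpyridinium ion esterifies the only free hydroxyl, so the isovalerate is placed on O2' with no change at either stereocentre.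

Step 9
Reactants: 14 (1R,2S)-1-(7-methoxy-2-oxo-2H-chromen-8-yl)-3-methyl-1-(triethylsilyloxy)but-3-en-2-yl 3-methylbutanoate
Product: 15 (1R,2S)-1-hydroxy-1-(7-methoxy-2-oxo-2H-chromen-8-yl)-3-methylbut-3-en-2-yl 3-methylbutanoate (the target)
Conditions: HF·pyridine, pyridine, THF, 0 °C
Reagents that add atoms: none
Why: Fluoride cleavage of the Si–O bond in a buffered, weakly acidic medium frees O1'–H under conditions that do not support base-mediated 1,2-acyl migration and are too mild to ionise the benzylic or allylic C–O bonds.

**Compound list**

1 | umbelliferone (7-hydroxy-2H-chromen-2-one) | O=c1ccc2ccc(O)cc2o1 | starting material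
2 | 7-hydroxy-8-iodo-2H-chromen-2-one | O=c1ccc2ccc(O)c(I)c2o1 | intermediate
3 | 8-iodo-7-methoxy-2H-chromen-2-one | COc1ccc2ccc(=O)oc2c1I | intermediate
4 | prenol (3-methylbut-2-en-1-ol) | CC(C)=CCO | starting material
5 | [(2R)-3,3-dimethyloxiran-2-yl]methanol | CC1(C)[C@H](O1)CO | intermediate
6 | (2S)-3,3-dimethyloxirane-2-carbaldehyde | CC1(C)[C@H](O1)C=O | intermediate
7 | (7-methoxy-2-oxo-2H-chromen-8-yl)magnesium chloride, formed in the flask as its LiCl adduct | COc1ccc2ccc(=O)oc2c1[Mg]Cl | intermediate
8 | chloromagnesium (R)-[(2R)-3,3-dimethyloxiran-2-yl](7-methoxy-2-oxo-2H-chromen-8-yl)methanolate, formed in the flask | CC1(C)[C@H](O1)[C@H](O[Mg]Cl)c1c(OC)ccc2ccc(=O)oc12 | intermediate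
9 | 8-[(R)-[(2R)-3,3-dimethyloxiran-2-yl](hydroxy)methyl]-7-methoxy-2H-chromen-2-one (erythro epoxy alcohol) | CC1(C)[C@H](O1)[C@H](O)c1c(OC)ccc2ccc(=O)oc12 | intermediate
10 | 8-[(R)-[(2R)-3,3-dimethyloxiran-2-yl](triethylsilyloxy)methyl]-7-methoxy-2H-chromen-2-one | CC1(C)[C@H](O1)[C@H](O[Si](CC)(CC)CC)c1c(OC)ccc2ccc(=O)oc12 | intermediate
11 | diethylaluminium (1R,2S)-1-(7-methoxy-2-oxo-2H-chromen-8-yl)-3-methyl-1-(triethylsilyloxy)but-3-en-2-olate, formed in the flask | C=C(C)[C@H](O[Al](CC)CC)[C@H](O[Si](CC)(CC)CC)c1c(OC)ccc2ccc(=O)oc12 | intermediate
12 | 8-[(1R,2S)-2-hydroxy-3-methyl-1-(triethylsilyloxy)but-3-en-1-yl]-7-methoxy-2H-chromen-2-one | C=C(C)[C@H](O)[C@H](O[Si](CC)(CC)CC)c1c(OC)ccc2ccc(=O)oc12 | intermediate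
13 | isovaleric anhydride (3-methylbutanoic anhydride) | CC(C)CC(=O)OC(=O)CC(C)C | starting material
14 | (1R,2S)-1-(7-methoxy-2-oxo-2H-chromen-8-yl)-3-methyl-1-(triethylsilyloxy)but-3-en-2-yl 3-methylbutanoate | C=C(C)[C@H](OC(=O)CC(C)C)[C@H](O[Si](CC)(CC)CC)c1c(OC)ccc2ccc(=O)oc12 | intermediate
15 | (1R,2S)-1-hydroxy-1-(7-methoxy-2-oxo-2H-chromen-8-yl)-3-methylbut-3-en-2-yl 3-methylbutanoate | C=C(C)[C@H](OC(=O)CC(C)C)[C@H](O)c1c(OC)ccc2ccc(=O)oc12 | target

**Count and risks**

Total step count: 9. Longest linear sequence: 7 steps (steps 1, 2, 5, 6, 7, 8, 9 from umbelliferone; equally steps 3, 4, 5, 6, 7, 8, 9 from prenol).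

Steps most likely to fail:

1. Step 5. The aryl group may approach the carbonyl with poor facial selectivity (a chelated or anti-Felkin approach competing with the intended one), which would erode the configuration at C1'. The fallback sets out from 9 as it is obtained in step 5, whatever its composition at C1', and comes back to 9. The material is oxidised with Dess–Martin periodinane (NaHCO3, CH2Cl2, 0 °C → rt) to the single aryl oxiranyl ketone 8-[(2S)-3,3-dimethyloxirane-2-carbonyl]-7-methoxy-2H-chromen-2-one F1. F1 is then reduced with Zn(BH4)2 in Et2O at −20 °C; zinc bridges the carbonyl and oxirane oxygens and hydride enters from the face away from C3', which is the known route from 2,3-epoxy ketones to erythro epoxy alcohols and does not touch the lactone.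

2. Step 7. The aluminium amide may engage the lactone carbonyl (ring opening or ethyl transfer) instead of the oxirane, or the silyl group may migrate from O1' to O2' at the alkoxide stage. The fallback sets out from 10 and comes back at 12 without any new compound (F0). The oxirane is opened by a radical pathway instead of a basic one: Cp2TiCl, the trivalent titanium chloride made in the flask from Cp2TiCl2 and Mn dust in dry THF at rt, cleaves the C3'–O bond homolytically to the tertiary C3' radical with titanium on O2'. Loss of a methyl hydrogen to a second titanium centre (mixed disproportionation, or trapping followed by β-hydride elimination) then gives the isopropenyl group. The C2'–O bond is never broken, and mild aqueous work-up releases 12.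

3. Step 3. The small epoxy alcohol may be opened at C3 by isopropoxide or tartrate on titanium and may be lost during isolation because it is volatile and water-soluble, with erosion of enantiomeric purity. The fallback sets out from 4 and comes back at 6, bypassing 5 and step 4. Prenol is oxidised with MnO2 in CH2Cl2 to 3-methylbut-2-enal F2 (also an article of commerce). F2 is then epoxidised by amine catalysis (iminium activation, conjugate addition of tert-butyl hydroperoxide, enamine ring closure that sets C2) with a secondary dibenzylammonium salt of a chiral BINOL-derived phosphoric acid. The enantiomer of the phosphate that gives the (S)-aldehyde is chosen by correlating the sign of rotation with a small sample made through steps 3 and 4.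

**Further compounds**

F1 | step 5 | 8-[(2S)-3,3-dimethyloxirane-2-carbonyl]-7-methoxy-2H-chromen-2-one | CC1(C)[C@H](O1)C(=O)c1c(OC)ccc2ccc(=O)oc12
F0 | step 7 | none | none
F2 | step 3 | 3-methylbut-2-enal | CC(C)=CC=O
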